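## The problem

Atom numbering used throughout: C1 is the quaternary, methyl-bearing fusion carbon, C2 and C3 are the cyclopentane methylenes, C4 is the isopropyl carbinol, C5 the fusion CH, C6 the acyloxy carbon, C7 a methylene, C8(CH3)=C9 the olefin and C10 a methylene.

Target 21 is the (E)-p-coumarate of a daucane diol: a cyclopentane (C1–C5) fused through the C1–C5 bond to a cycloheptene (C1, C5–C10). Four contiguous stereocentres surround the fusion: C1 (R), C4 (R), C5 (S) and C6 (S). The C1 methyl, the C4 hydroxyl and the C5–C6 bond lie on one face of the five-membered ring; the isopropyl group and H-5 lie on the other (trans fusion), and the C6 oxygen is cis to H-5. C4 is the natural control element: once fixed, it can steer a methyl nucleophile to C1 (anti to isopropyl) and, through its hydroxyl, a hydride to C6. C5 is epimerisable whenever C6 is a ketone, so it has to end up correct by thermodynamic preference. The fragile points are the tertiary β-hydroxy ketone stage (retro-aldol, dehydration), the C8=C9 olefin (β,γ to C6, prone to drift into conjugation) and the coumarate (free phenol, Michael acceptor, labile ester), which must therefore come last with the phenol masked. The enabling feature is that C1, C6, C7, C8 with its methyl, C9 and C10, plus the oxygen on C6, are the six carbons of a 2-alkoxy-4-methylphenyl ring carrying the C2–C3–C4 chain at C1. C5 then sits between C1 and C6 exactly like a carbene carbon inserted into that aryl bond, with C4 as the carbonyl of a diazoketone. The ring expansion must therefore occur at the oxygen-bearing ortho bond, against the usual preference for the unsubstituted one, and its single stereocentre must be handed on to C4 before it is lost.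

## Retrosynthesis

**Ester bond C6–O.** Target 21 is traced through its silyl ether 20 to diol 16 and acid 19, the phenol-protected form of p-coumaric acid 17. This cut comes first because the cinnamate would not survive organometallic or hydride steps. Only the secondary hydroxyl of 16 can be acylated, so no protection is needed on the diol. The forward step only has to acylate a hindered secondary alcohol.

**C6–H bond.** Diol 16 is traced to β-hydroxy ketone 15. Creating C6 by reduction, rather than carrying it, lets the C4 hydroxyl control it by internal hydride delivery and removes one stereocentre from every earlier intermediate. The forward reaction has to be a directed 1,3-anti reduction that neither epimerises C5 nor moves the C8=C9 olefin.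

**C1–CH3 bond (and C5–H).** Ketone 15 is traced to enone 13 and a methyl cuprate. A quaternary centre next to two other substituted carbons is best made from a flat carbon, and C1 is β to the C6 carbonyl once a C5=C1 double bond exists. Alkylation at C1 would instead need a carbonyl at C2 or C10, which the target lacks. The precursor has one stereocentre (C4) instead of three. The forward step must add to a tetrasubstituted enone on the face anti to isopropyl, and C5 must then settle trans.

**Enone 13 from the arene-derived triene (no skeletal bond cut).** Enone 13 is the hydrolysed and conjugated form of enol ether 11: water replaces methanol at C6 (via dienone 12) and H-5 moves to C10. This reveals a 1-methoxycycloheptatriene, the signature of an expanded anisole ring. Compound 11 in turn comes from bromide 10 by hydrodebromination; the bromine is a temporary blocking group whose purpose lies in the key step.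

**C4–isopropyl bond.** Alcohol 10 is traced to ketone 8 and isopropylmagnesium chloride 9. This has to be the first operation after ring formation. The C5 centre of 8 is α to a ketone and doubly allylic, so it must set C4 before it is erased; from then on C4 carries the chirality.

**Key disconnection, bonds C1–C5 and C5–C6.** Ketone 8 is traced to diazoketone 7, in which both rings and every stereocentre are gone and the seven-membered ring is a benzene ring. Neighbouring cuts of the hydroazulene would need two separate ring closures. The forward reaction must add the carbenoid across the methoxy-bearing ortho bond and must do so enantioselectively. Ortho substituents normally send the carbenoid to the free ortho bond, so the other ortho position of 7 is occupied by bromine.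

**Side chain.** Diazoketone 7 comes from acid 5 through acid chloride 6. Acid 5 comes from cinnamic acid 4, the Knoevenagel–Doebner product of aldehyde 2 and malonic acid 3. Aldehyde 2 is the ortho-formylation product of commercial 3-bromo-5-methylanisole 1. All of this is routine aromatic chemistry.

## Roads not taken

**Alternative 1:** The seven-membered ring is cut at C7–C8 and C9–C10. In the forward sense a monovalent rhodium catalyst opens the C5–C10 bond of a ring-fused 2-siloxyvinylcyclopropane, propyne A2 inserts, and reductive elimination gives the bicyclic silyl enol ether A1.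
- Merits: the ring arrives with C8=C9 where it must stay and with C6 as a silyl enol ether that can be unmasked by kinetic protonation. C1 and C4 are already in place.
- Weak points: the vinylcyclopropane must carry two fully substituted stereocentres on a bicyclo[3.1.0]hexane, which is a multistep enantioselective synthesis in itself. A bond to a quaternary cyclopropane carbon has to be cleaved. Nothing in the substrate secures the orientation of A2 (methyl at C8, not C9).
- Comparison: in the endgame this road is better, because no proton has to be moved through an enolisable ketone. The chosen plan sets against it a flat, cheap aromatic precursor and the formation of both rings in one step.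

**Alternative 2:** The cut is at C1–C2 and C5–C6 of a cyclohexene that is later contracted. Methacrolein A4 and 2-isopropylbuta-1,3-diene A5 combine in a para-selective Diels–Alder reaction under a chiral oxazaborolidinium Lewis acid to give aldehyde A3 with C1 set. Ozonolysis of the ring olefin and an intramolecular aldol reaction then build the cyclopentane with the isopropyl carbinol.
- Merits: the quaternary centre C1 is fixed by one of the most dependable catalytic asymmetric reactions. For absolute configuration this is more certain than an asymmetric arene cyclopropanation.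
- Weak points: A3 holds eleven of the fifteen skeletal carbons and no seven-membered ring. The aldol step must control C4 and C5 on a retro-aldol-prone product, and the cycloheptene still has to be annulated over many steps.
- Comparison: the chosen plan is weaker in enantiocontrol but far shorter in skeleton building.

**Alternative 3:** C5–C6 and C1–C10 are cut without forming a ring. 2-Lithio-1,3-dithiane A8 adds to (R)-4-(tert-butyldimethylsilyloxy)-2-methylcyclopent-2-enone A7 anti to the silyloxy group, and the enolate is alkylated at C1 by the (Z)-allylic bromide A9, giving cyclopentanone A6.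
- Merits: the trans relation of C1 and C5 is fixed kinetically and reliably, and the C8 olefin geometry is carried in from A9. The chosen plan leaves C5 to thermodynamic control, so this road is better on that point.
- Weak points: the seven-membered ring still has to be closed from the dithiane. The ring ketone sits on C2 and must be removed, the silyl ether carbon must be oxidised and given the isopropyl group, and the β-silyloxy enolate can eliminate.
- Comparison: the step count is clearly higher, and the chosen plan answers with brevity.

Key step: step 5

Remark on the chemistry: the sense of asymmetric induction of Rh2(S-PTTL)4 with this substrate is assumed; if the (8aR) ketone predominates, the catalyst from (R)-tert-leucine is used and nothing else changes.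
Remark on the chemistry: azulene locants are used in names; C1, C4, C5 and C6 of the target numbering are C8a, C3, C3a and C4 of the azulen-4-one names.

**Step 1**
Reactants: 1 1-bromo-3-methoxy-5-methylbenzene
Product: 2 2-bromo-6-methoxy-4-methylbenzaldehyde
Conditions: LDA, THF, −78 °C; DMF; aq. NH4Cl
Reagents that add atoms: N,N-dimethylformamide, CN(C)C=O
Why: Directed ortho-metalation: the hydrogen between bromine and methoxy is the most acidic of 1, and LDA removes it at −78 °C, where the 2-bromoaryllithium does not yet lose LiBr; formylation with DMF (Bouveault aldehyde synthesis) then gives 2.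

**Step 2**
Reactants: 2 2-bromo-6-methoxy-4-methylbenzaldehyde; 3 malonic acid
Product: 4 (2E)-3-(2-bromo-6-methoxy-4-methylphenyl)prop-2-enoic acid
Conditions: pyridine, piperidine (cat.), 100 °C
Reagents that add atoms: none
Why: Knoevenagel–Doebner condensation; amine-catalysed condensation with decarboxylation gives the (E)-cinnamic acid, and ortho,ortho′-disubstituted benzaldehydes are still reactive enough.

**Step 3**
Reactants: 4 (2E)-3-(2-bromo-6-methoxy-4-methylphenyl)prop-2-enoic acid
Product: 5 3-(2-bromo-6-methoxy-4-methylphenyl)propanoic acid
Conditions: H2 (4 atm), RhCl(PPh3)3 (5 mol %), THF/EtOH, 50 °C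
Reagents that add atoms: none
Why: Homogeneous hydrogenation with RhCl(PPh3)3 (monovalent rhodium) saturates the disubstituted olefin and leaves the aryl bromide alone, which heterogeneous palladium would endanger.

**Step 4**
Reactants: 5 3-(2-bromo-6-methoxy-4-methylphenyl)propanoic acid
Product: 7 4-(2-bromo-6-methoxy-4-methylphenyl)-1-diazobutan-2-one, via acid chloride 6 (not isolated)
Conditions: (COCl)2, DMF (cat.), CH2Cl2, 0 to 23 °C; then CH2N2 (3 equiv), Et2O, 0 °C
Reagents that add atoms: diazomethane, C=[N+]=[N-]; oxalyl chloride, O=C(Cl)C(Cl)=O (chlorine of 6 only)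
Why: Acid chloride formation followed by acylation of diazomethane (first stage of the Arndt–Eistert sequence); the excess diazomethane takes up the hydrogen chloride, so no chloromethyl ketone forms.

**Step 5**
Reactants: 7 4-(2-bromo-6-methoxy-4-methylphenyl)-1-diazobutan-2-one
Product: 8 (8aS)-4-bromo-8-methoxy-6-methyl-3,8a-dihydroazulen-1(2H)-one
Conditions: Rh2(S-PTTL)4 (1 mol %), CH2Cl2, 0 °C, slow addition of 7; used crude
Reagents that add atoms: none
Why: Intramolecular Büchner reaction: Rh2(S-PTTL)4 (dirhodium tetrakis[N-phthaloyl-(S)-tert-leucinate], divalent rhodium) expels dinitrogen from 7, and the electrophilic carbenoid at C5 adds across the aryl C1–C6 bond; bond C1–C5 closes the five-membered ring through a five-membered transition state at the ipso carbon, and bond C5–C6 completes a norcaradiene. The seven-membered ring is then closed by disrotatory 6π electrocyclic opening of the C1–C6 cyclopropane bond, a ring expansion of the arene; the methoxy donor on C6 and the acyl group on C5 should hold the product on the cycloheptatriene side. The closest known reaction type is the dirhodium-carboxylate-catalysed cyclisation of 1-diazo-4-arylbutan-2-ones to 3,8a-dihydroazulen-1(2H)-ones, including enantioselective variants with chiral ligands. The only new stereocentre, C8a (C5 of the target), is set by the catalyst, whose phthalimido-tert-leucinate ligands differentiate the two faces of the carbenoid as it meets the ring. The step needs regioselectivity between the two ortho bonds, and because ortho substituents normally divert the carbenoid to an unsubstituted ortho bond, the other ortho carbon carries bromine, which is larger than the methoxy oxygen and makes its bond the less nucleophilic one, while methoxy on C6 and methyl para to C1 stabilise the charge that builds up as the carbenoid bonds to C1. Slow addition suppresses carbenoid dimerisation. Ketone 8 is labile to acid and base at C8a and goes into step 6 without purification.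

**Step 6**
Reactants: 8 (8aS)-4-bromo-8-methoxy-6-methyl-3,8a-dihydroazulen-1(2H)-one; 9 isopropylmagnesium chloride
Product: 10 (1R,8aR)-4-bromo-8-methoxy-6-methyl-1-(propan-2-yl)-1,2,3,8a-tetrahydroazulen-1-ol
Conditions: CeCl3, THF, −78 °C; aq. NH4Cl
Reagents that add atoms: none
Why: 1,2-Addition of an organocerium reagent (Grignard reagent transmetalated with CeCl3); its low basicity avoids enolisation at the acidic C8a–H and β-hydride reduction. It should attack the cyclopentanone from the face of H-8a, anti to the enol ether carbon on C8a, so isopropyl ends up cis to H-8a and the hydroxyl cis to C8.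

**Step 7**
Reactants: 10 (1R,8aR)-4-bromo-8-methoxy-6-methyl-1-(propan-2-yl)-1,2,3,8a-tetrahydroazulen-1-ol
Product: 11 (1R,8aR)-8-methoxy-6-methyl-1-(propan-2-yl)-1,2,3,8a-tetrahydroazulen-1-ol
Conditions: Pd(PPh3)4 (5 mol %), Bu3SnH, THF, 40 °C
Reagents that add atoms: none
Why: Palladium-catalysed hydrodehalogenation of an alkenyl bromide (oxidative addition to zerovalent palladium, hydride transfer from tin, reductive elimination) replaces bromine by hydrogen without moving double bonds; C8a is no longer next to a carbonyl group, so it survives.

**Step 8**
Reactants: 11 (1R,8aR)-8-methoxy-6-methyl-1-(propan-2-yl)-1,2,3,8a-tetrahydroazulen-1-ol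
Product: 13 (3R)-3-hydroxy-6-methyl-3-(propan-2-yl)-2,3,5,8-tetrahydroazulen-4(1H)-one, via dienone 12 (not isolated)
Conditions: (CO2H)2, THF/H2O, 0 °C; then Et3N (0.3 equiv), CH2Cl2, 0 °C, stopped at first conjugated isomer
Reagents that add atoms: water, O
Why: Enol ether hydrolysis by protonation at C7, the usual course for 1-alkoxycycloheptatrienes (which give cyclohepta-3,5-dienones), exposes the C6 ketone in 12. Its C5–H, now flanked by the carbonyl and the diene, is then moved to C10 by a catalytic amine (β,γ to α,β conjugation, the same 1,3-proton shift that turns 3,8a-dihydroazulenones into their 3,4-dihydro isomers). C5 is erased, while C4 and the isolated C8=C9 olefin remain.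

**Step 9**
Reactants: 13 (3R)-3-hydroxy-6-methyl-3-(propan-2-yl)-2,3,5,8-tetrahydroazulen-4(1H)-one
Product: 15 (3R,3aR,8aR)-3-hydroxy-6,8a-dimethyl-3-(propan-2-yl)-2,3,3a,5,8,8a-hexahydroazulen-4(1H)-one, via bis(silyl) ether 14 (not isolated)
Conditions: Me2CuLi (from MeLi and CuI), TMSCl, THF/Et2O, −78 to −30 °C; then 1 M HCl, THF, 0 °C
Reagents that add atoms: lithium dimethylcuprate, [Li+].C[Cu-]C; chlorotrimethylsilane, C[Si](C)(C)Cl (silicon of 14 only)
Why: TMSCl-accelerated conjugate addition of a Gilman cuprate to the β,β-disubstituted enone; methyl should enter C8a (C1 of the target) anti to the isopropyl group of the neighbouring carbinol, cis to its oxygen, and the enolate is trapped as silyl enol ether 14. Acidic work-up removes both silyl groups and protonates C3a (C5); the trans-fused β-hydroxy ketone, whose carbonyl carbon is cis to the small hydroxyl and methyl groups and can accept a hydrogen bond from the hydroxyl, is expected to be the stable epimer.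

**Step 10**
Reactants: 15 (3R,3aR,8aR)-3-hydroxy-6,8a-dimethyl-3-(propan-2-yl)-2,3,3a,5,8,8a-hexahydroazulen-4(1H)-one
Product: 16 (3R,3aS,4S,8aR)-6,8a-dimethyl-3-(propan-2-yl)-1,2,3,3a,4,5,8,8a-octahydroazulene-3,4-diol
Conditions: Me4NBH(OAc)3, MeCN/AcOH (1:1), −30 °C
Reagents that add atoms: none
Why: Evans–Saksena hydroxyl-directed reduction: the tertiary hydroxyl exchanges an acetate on boron and hydride is delivered within the complex to the ketone face on the side of that oxygen, giving the 1,3-anti diol (4S, hydroxyl cis to H-3a). The cold, weakly acidic medium should not move the β,γ-olefin.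

**Step 11**
Reactants: 17 p-coumaric acid
Product: 19 (2E)-3-[4-(tert-butyldimethylsilyloxy)phenyl]prop-2-enoic acid, via bis(silyl) derivative 18 (not isolated)
Conditions: TBSCl (2.5 equiv), imidazole, DMF, 23 °C; then AcOH, THF/H2O, 23 °C
Reagents that add atoms: tert-butyldimethylsilyl chloride, CC(C)(C)[Si](C)(C)Cl
Why: Silylation of phenol and carboxylic acid; the silyl ester is far more labile than the aryl silyl ether and is hydrolysed selectively by aqueous acetic acid.

**Step 12**
Reactants: 16 (3R,3aS,4S,8aR)-6,8a-dimethyl-3-(propan-2-yl)-1,2,3,3a,4,5,8,8a-octahydroazulene-3,4-diol; 19 (2E)-3-[4-(tert-butyldimethylsilyloxy)phenyl]prop-2-enoic acid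
Product: 20 (3R,3aS,4S,8aR)-3-hydroxy-6,8a-dimethyl-3-(propan-2-yl)-1,2,3,3a,4,5,8,8a-octahydroazulen-4-yl (2E)-3-[4-(tert-butyldimethylsilyloxy)phenyl]prop-2-enoate
Conditions: EDC·HCl, DMAP, CH2Cl2, 23 °C
Reagents that add atoms: none
Why: Steglich esterification (carbodiimide, DMAP); only the secondary hydroxyl is acylated because the tertiary one is too hindered, and the masked phenol cannot compete.

**Step 13**
Reactants: 20 (3R,3aS,4S,8aR)-3-hydroxy-6,8a-dimethyl-3-(propan-2-yl)-1,2,3,3a,4,5,8,8a-octahydroazulen-4-yl (2E)-3-[4-(tert-butyldimethylsilyloxy)phenyl]prop-2-enoate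
Product: 21 (3R,3aS,4S,8aR)-3-hydroxy-6,8a-dimethyl-3-(propan-2-yl)-1,2,3,3a,4,5,8,8a-octahydroazulen-4-yl (2E)-3-(4-hydroxyphenyl)prop-2-enoate
Conditions: TBAF, AcOH, THF, 0 °C
Reagents that add atoms: none
Why: Fluoride cleavage of the aryl silyl ether; buffering with acetic acid keeps the phenoxide from attacking the cinnamate and spares the ester and the olefin.

## Compound list

1 | 1-bromo-3-methoxy-5-methylbenzene (3-bromo-5-methylanisole) | COc1cc(C)cc(Br)c1 | starting material
2 | 2-bromo-6-methoxy-4-methylbenzaldehyde | COc1cc(C)cc(Br)c1C=O | intermediate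
3 | malonic acid | OC(=O)CC(O)=O | starting material
4 | (2E)-3-(2-bromo-6-methoxy-4-methylphenyl)prop-2-enoic acid | COc1cc(C)cc(Br)c1/C=C/C(O)=O | intermediate
5 | 3-(2-bromo-6-methoxy-4-methylphenyl)propanoic acid | COc1cc(C)cc(Br)c1CCC(O)=O | intermediate
6 | 3-(2-bromo-6-methoxy-4-methylphenyl)propanoyl chloride | COc1cc(C)cc(Br)c1CCC(Cl)=O | intermediate (not isolated)
7 | 4-(2-bromo-6-methoxy-4-methylphenyl)-1-diazobutan-2-one | COc1cc(C)cc(Br)c1CCC(=O)C=[N+]=[N-] | intermediate
8 | (8aS)-4-bromo-8-methoxy-6-methyl-3,8a-dihydroazulen-1(2H)-one | COC1=CC(C)=CC(Br)=C2CCC(=O)[C@H]12 | intermediate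
9 | isopropylmagnesium chloride | CC(C)[Mg]Cl | starting material
10 | (1R,8aR)-4-bromo-8-methoxy-6-methyl-1-(propan-2-yl)-1,2,3,8a-tetrahydroazulen-1-ol | COC1=CC(C)=CC(Br)=C2CC[C@@](O)(C(C)C)[C@H]12 | intermediate
11 | (1R,8aR)-8-methoxy-6-methyl-1-(propan-2-yl)-1,2,3,8a-tetrahydroazulen-1-ol | COC1=CC(C)=CC=C2CC[C@@](O)(C(C)C)[C@H]12 | intermediate
12 | (3R,3aR)-3-hydroxy-6-methyl-3-(propan-2-yl)-2,3,3a,5-tetrahydroazulen-4(1H)-one | O=C1CC(C)=CC=C2CC[C@@](O)(C(C)C)[C@H]12 | intermediate (not isolated)
13 | (3R)-3-hydroxy-6-methyl-3-(propan-2-yl)-2,3,5,8-tetrahydroazulen-4(1H)-one | O=C1CC(C)=CCC2=C1[C@](O)(C(C)C)CC2 | intermediate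
14 | (3R,8aR)-6,8a-dimethyl-3-(propan-2-yl)-3,4-bis(trimethylsilyloxy)-1,2,3,5,8,8a-hexahydroazulene | CC1=CC[C@@]2(C)CC[C@@](O[Si](C)(C)C)(C(C)C)C2=C(O[Si](C)(C)C)C1 | intermediate (not isolated)
15 | (3R,3aR,8aR)-3-hydroxy-6,8a-dimethyl-3-(propan-2-yl)-2,3,3a,5,8,8a-hexahydroazulen-4(1H)-one | CC1=CC[C@@]2(C)CC[C@@](O)(C(C)C)[C@@H]2C(=O)C1 | intermediate
16 | (3R,3aS,4S,8aR)-6,8a-dimethyl-3-(propan-2-yl)-1,2,3,3a,4,5,8,8a-octahydroazulene-3,4-diol | CC1=CC[C@@]2(C)CC[C@@](O)(C(C)C)[C@@H]2[C@@H](O)C1 | intermediate
17 | p-coumaric acid, (2E)-3-(4-hydroxyphenyl)prop-2-enoic acid | OC(=O)/C=C/c1ccc(O)cc1 | starting material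
18 | tert-butyldimethylsilyl (2E)-3-[4-(tert-butyldimethylsilyloxy)phenyl]prop-2-enoate | CC(C)(C)[Si](C)(C)OC(=O)/C=C/c1ccc(O[Si](C)(C)C(C)(C)C)cc1 | intermediate (not isolated)
19 | (2E)-3-[4-(tert-butyldimethylsilyloxy)phenyl]prop-2-enoic acid | OC(=O)/C=C/c1ccc(O[Si](C)(C)C(C)(C)C)cc1 | intermediate
20 | (3R,3aS,4S,8aR)-3-hydroxy-6,8a-dimethyl-3-(propan-2-yl)-1,2,3,3a,4,5,8,8a-octahydroazulen-4-yl (2E)-3-[4-(tert-butyldimethylsilyloxy)phenyl]prop-2-enoate | CC1=CC[C@@]2(C)CC[C@@](O)(C(C)C)[C@@H]2[C@@H](OC(=O)/C=C/c2ccc(O[Si](C)(C)C(C)(C)C)cc2)C1 | intermediate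
21 | (3R,3aS,4S,8aR)-3-hydroxy-6,8a-dimethyl-3-(propan-2-yl)-1,2,3,3a,4,5,8,8a-octahydroazulen-4-yl (2E)-3-(4-hydroxyphenyl)prop-2-enoate | CC1=CC[C@@]2(C)CC[C@@](O)(C(C)C)[C@@H]2[C@@H](OC(=O)/C=C/c2ccc(O)cc2)C1 | target

## Step count and least certain steps

Total step count: 13. Longest linear sequence: 12 (steps 1–10, 12 and 13; step 11 prepares the acid component).

**Step 5 (key step).** The most likely failure is insufficient enantioface discrimination: acceptor-only diazoketones on an ortho,ortho′-disubstituted ring are demanding substrates for chiral carboxylates. Partial loss of configuration by enolisation at C8a before step 6 is a second risk. Diversion of the carbenoid to the brominated ortho bond is considered less likely.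

The fallback sets out from 7 and replaces asymmetric catalysis by resolution. Rh2(OAc)4 (dirhodium tetraacetate, divalent rhodium) in CH2Cl2 should give the racemic ketone, that is 8 together with its antipode (8aR)-4-bromo-8-methoxy-6-methyl-3,8a-dihydroazulen-1(2H)-one F1. Addition of 9 with CeCl3 as in step 6 then gives 10 together with (1S,8aS)-4-bromo-8-methoxy-6-methyl-1-(propan-2-yl)-1,2,3,8a-tetrahydroazulen-1-ol F2. The two alcohols are separated by preparative chromatography on a cellulose-carbamate chiral stationary phase, and the route is rejoined at 10.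

**Step 8.** The proton shift may not stop at 13. Deprotonation on the C7 side, or a further shift from the C5-side enolate, would carry the C8=C9 double bond into conjugation and give cross- or linearly conjugated dienones, since 13 is probably not the most stable isomer. Dehydration or retro-aldol cleavage of the tertiary β-hydroxy ketone is a second risk.

The fallback sets out from 8 (either configuration serves, so no chiral catalyst is needed) and performs the proton shift while C4 is still the ketone and only one hydrogen is activated. Pd(PPh3)4 and Bu3SnH give (8aS)-8-methoxy-6-methyl-3,8a-dihydroazulen-1(2H)-one F3. Et3N in CH2Cl2 gives the achiral conjugated trienone 8-methoxy-6-methyl-3,4-dihydroazulen-1(2H)-one F4. 1,2-Addition of 9 with CeCl3 gives racemic tertiary allylic alcohol, (1R)-8-methoxy-6-methyl-1-(propan-2-yl)-1,2,3,4-tetrahydroazulen-1-ol F5 and its antipode (1S)-8-methoxy-6-methyl-1-(propan-2-yl)-1,2,3,4-tetrahydroazulen-1-ol F6, which are separated on a chiral stationary phase. Dilute aqueous oxalic acid then hydrolyses the enol ether of F5 by protonation at C7, and the route is rejoined at 13. The price is that absolute configuration comes from a resolution, and the hydrolysis must again protonate C7 and not C9.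

**Step 9.** The cuprate may enolise the ketone at C7 instead of adding, or add slowly to the tetrasubstituted enone and lose facial selectivity; C5 may also be protonated to give the cis-fused epimer.

The fallback sets out from 13 and makes the methyl group from a cyclopropane.
- Luche reduction (NaBH4, CeCl3, MeOH) gives allylic diol (3R)-6-methyl-3-(propan-2-yl)-1,2,3,4,5,8-hexahydroazulene-3,4-diol F7.
- Hydroxyl-directed Simmons–Smith cyclopropanation (Et2Zn, CH2I2) of the tetrasubstituted allylic olefin, delivered syn to the tertiary hydroxyl on the face left open by the isopropyl group, gives (3R)-6-methyl-3-(propan-2-yl)-1,2,3,4,5,8-hexahydro-3a,8a-methanoazulene-3,4-diol F8.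
- Dess–Martin oxidation gives cyclopropyl ketone (3R)-3-hydroxy-6-methyl-3-(propan-2-yl)-2,3,5,8-tetrahydro-3a,8a-methanoazulen-4(1H)-one F9.
- Lithium in liquid ammonia cleaves the cyclopropane bond that overlaps with the carbonyl π system (C3a–CH2), leaving the methyl group on C8a and an enolate that is protonated.

The route is rejoined at 15.

**Step 10.** Ligand exchange at the hindered tertiary hydroxyl may be slow, so that undirected hydride delivery from the opposite, less hindered face competes; prolonged exposure to acid could also move the olefin.

The fallback sets out from 15 and uses the wrong-face reduction on purpose. NaBH4 in MeOH at low temperature should give the epimer (3R,3aS,4R,8aR)-6,8a-dimethyl-3-(propan-2-yl)-1,2,3,3a,4,5,8,8a-octahydroazulene-3,4-diol F10. Mitsunobu esterification of F10 with 19 (PPh3, DIAD, toluene) inverts C4 and forms the ester in one operation, and the route is rejoined at 20.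

## Further compounds

F1 | step 5 | (8aR)-4-bromo-8-methoxy-6-methyl-3,8a-dihydroazulen-1(2H)-one | COC1=CC(C)=CC(Br)=C2CCC(=O)[C@@H]12
F2 | step 5 | (1S,8aS)-4-bromo-8-methoxy-6-methyl-1-(propan-2-yl)-1,2,3,8a-tetrahydroazulen-1-ol | COC1=CC(C)=CC(Br)=C2CC[C@](O)(C(C)C)[C@@H]12
F3 | step 8 | (8aS)-8-methoxy-6-methyl-3,8a-dihydroazulen-1(2H)-one | COC1=CC(C)=CC=C2CCC(=O)[C@H]12
F4 | step 8 | 8-methoxy-6-methyl-3,4-dihydroazulen-1(2H)-one | COC1=CC(C)=CCC2=C1C(=O)CC2
F5 | step 8 | (1R)-8-methoxy-6-methyl-1-(propan-2-yl)-1,2,3,4-tetrahydroazulen-1-ol | COC1=CC(C)=CCC2=C1[C@](O)(C(C)C)CC2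
F6 | step 8 | (1S)-8-methoxy-6-methyl-1-(propan-2-yl)-1,2,3,4-tetrahydroazulen-1-ol | COC1=CC(C)=CCC2=C1[C@@](O)(C(C)C)CC2
F7 | step 9 | (3R)-6-methyl-3-(propan-2-yl)-1,2,3,4,5,8-hexahydroazulene-3,4-diol (C4 configuration left open, centre removed again) | OC1CC(C)=CCC2=C1[C@](O)(C(C)C)CC2
F8 | step 9 | (3R)-6-methyl-3-(propan-2-yl)-1,2,3,4,5,8-hexahydro-3a,8a-methanoazulene-3,4-diol (methano bridge cis to the 3-hydroxyl, C4 left open) | CC1=CC[C@@]23CC[C@@](O)(C(C)C)[C@@]2(C3)C(O)C1
F9 | step 9 | (3R)-3-hydroxy-6-methyl-3-(propan-2-yl)-2,3,5,8-tetrahydro-3a,8a-methanoazulen-4(1H)-one (methano bridge cis to the 3-hydroxyl) | CC1=CC[C@@]23CC[C@@](O)(C(C)C)[C@@]2(C3)C(=O)C1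
F10 | step 10 | (3R,3aS,4R,8aR)-6,8a-dimethyl-3-(propan-2-yl)-1,2,3,3a,4,5,8,8a-octahydroazulene-3,4-diol | CC1=CC[C@@]2(C)CC[C@@](O)(C(C)C)[C@@H]2[C@H](O)C1
A1 | alternative 1 | (3R,8aR)-4-(tert-butyldimethylsilyloxy)-6,8a-dimethyl-3-(propan-2-yl)-3-(triethylsilyloxy)-1,2,3,5,8,8a-hexahydroazulene | CC1=CC[C@@]2(C)CC[C@@](O[Si](CC)(CC)CC)(C(C)C)C2=C(O[Si](C)(C)C(C)(C)C)C1
A2 | alternative 1 | propyne | CC#C
A3 | alternative 2 | (S)-4-isopropyl-1-methylcyclohex-3-ene-1-carbaldehyde | O=C[C@]1(C)CC=C(C(C)C)CC1
A4 | alternative 2 | methacrolein | CC(=C)C=O
A5 | alternative 2 | 2-isopropylbuta-1,3-diene | C=CC(=C)C(C)C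
A6 | alternative 3 | 2,2,3-trisubstituted cyclopentanone carrying the dithianyl group, the silyloxy group and the (Z)-4-pivaloyloxy-3-methylbut-2-enyl chain | C/C(COC(=O)C(C)(C)C)=C/C[C@@]1(C)C(=O)C[C@@H](O[Si](C)(C)C(C)(C)C)[C@@H]1C2SCCCS2
A7 | alternative 3 | (R)-4-(tert-butyldimethylsilyloxy)-2-methylcyclopent-2-enone | CC1=C[C@H](O[Si](C)(C)C(C)(C)C)CC1=O
A8 | alternative 3 | 2-lithio-1,3-dithiane | [Li]C1SCCCS1
A9 | alternative 3 | (Z)-4-bromo-2-methylbut-2-en-1-yl pivalate | C/C(COC(=O)C(C)(C)C)=C/CBr
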